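**Retrosynthetic overview**

1. Target 20 ⇐ ester equilibration and hydrolysis ⇐ methyl ester 18 ⇐ Wolff ring contraction of the seven-membered 2-diazoketone 16. Enabling feature: in the cyclohexane, the CH that carries CO2H lies between the side-chain CH and a CH2, and its carboxyl carbon is exocyclic; this ring-CH–C(=O)O unit is what a 1,2-shift leaves when the carbonyl carbon of a cycloheptanone is pushed out of the ring.
2. 16 ⇐ regiospecific diazo transfer ⇐ silyl enol ether 13 ⇐ copper-catalysed asymmetric conjugate addition of the alkylzirconium from vinylchromene 11 to 4,4-dimethylcyclohept-2-enone 3. The ketone steers C–C bond formation next to the gem-dimethyl carbon, its enolate marks the carbon that will carry the carboxyl group, and the ketone carbon itself becomes the carboxyl carbon.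
3. 3 ⇐ one-carbon ring expansion of 4,4-dimethylcyclohex-2-enone 1 with ethyl diazoacetate, then decarboxylation.
4. 11 ⇐ Wittig ⇐ oxidation ⇐ ring-closing metathesis ⇐ palladium-catalysed asymmetric etherification of vinylphenol 6 with isoprene monoepoxide 7 (sets the quaternary ether center) ⇐ atranol 4.
5. Ring order: seven-membered carbocycle (step 1), pyran ring of the chromene (step 6), cyclohexane by contraction of the seven-membered ring (step 11).

Key step: step 11

Assumption: compounds 1, 4 and racemic 7 are taken as purchasable, and the ligand enantiomers in steps 5 and 9 are assigned by the usual empirical models for these catalyst families; if the sense of induction proves opposite, the mirror-image ligand is used.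

**Route**

Step 1
Reactants: 1 4,4-dimethylcyclohex-2-en-1-one
Product: 2 ethyl 5,5-dimethyl-2-oxocyclohept-3-ene-1-carboxylate
Conditions: N2CHCO2Et, BF3·OEt2, CH2Cl2, 0 °C to rt
Reagents that add atoms: ethyl diazoacetate, CCOC(=O)C=[N+]=[N-]
Why: Lewis-acid-promoted diazoacetate homologation (Tiffeneau–Demjanov-type ring expansion) in which the saturated α-CH2 should migrate in preference to the alkenyl carbon, so the enone survives and the gem-dimethyl carbon ends γ to the carbonyl, while the hindered β-carbon disfavours dipolar cycloaddition to the C=C bond.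

Step 2
Reactants: 2 ethyl 5,5-dimethyl-2-oxocyclohept-3-ene-1-carboxylate
Product: 3 4,4-dimethylcyclohept-2-en-1-one
Conditions: 2 M aq. H2SO4, 1,4-dioxane, 100 °C
Reagents that add atoms: none
Why: Acid-catalysed ester hydrolysis and decarboxylation of the β-keto acid; the enone cannot leave conjugation because its γ-carbon is quaternary.

Step 3
Reactants: 4 2,6-dihydroxy-4-methylbenzaldehyde (atranol)
Product: 5 2-hydroxy-4-methyl-6-(triisopropylsilyloxy)benzaldehyde
Conditions: iPr3SiCl (1.05 equiv), imidazole, DMF, 0 °C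
Reagents that add atoms: chlorotriisopropylsilane, CC(C)[Si](Cl)(C(C)C)C(C)C
Why: Silyl ether formation on one of the two equivalent phenols; the remaining hydroxyl is hydrogen-bonded to the aldehyde, which should slow a second silylation.

Step 4
Reactants: 5 2-hydroxy-4-methyl-6-(triisopropylsilyloxy)benzaldehyde
Product: 6 2-ethenyl-5-methyl-3-(triisopropylsilyloxy)phenol
Conditions: Ph3PCH3Br (2.5 equiv), KOtBu (2.4 equiv), THF, 0 °C to rt
Reagents that add atoms: methyltriphenylphosphonium bromide, C[P+](c1ccccc1)(c1ccccc1)c1ccccc1.[Br-]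
Why: Wittig methylenation run with excess ylide because the phenol is carried as its phenoxide; the aryl silyl ether is inert to the ylide.

Step 5
Reactants: 6 2-ethenyl-5-methyl-3-(triisopropylsilyloxy)phenol; 7 2-ethenyl-2-methyloxirane (isoprene monoepoxide, racemic)
Product: 8 (2S)-2-[2-ethenyl-5-methyl-3-(triisopropylsilyloxy)phenoxy]-2-methylbut-3-en-1-ol
Conditions: 7 (1.2 equiv, slow addition), Pd2(dba)3·CHCl3 (1 mol%), (R,R)-N,N'-(cyclohexane-1,2-diyl)bis(2-diphenylphosphinobenzamide) (3 mol%), CH2Cl2, rt
Reagents that add atoms: none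
Why: Tsuji–Trost-type dynamic kinetic asymmetric allylic etherification: zerovalent palladium ionises both enantiomers of 7 to interconverting π-allyl palladium alkoxides, the alkoxide takes the phenol proton and the phenoxide is returned to the substituted allyl terminus, the chiral bisphosphine pocket deciding the (S) configuration of the new quaternary ether carbon.

Step 6
Reactants: 8 (2S)-2-[2-ethenyl-5-methyl-3-(triisopropylsilyloxy)phenoxy]-2-methylbut-3-en-1-ol
Product: 9 [(2S)-2,7-dimethyl-5-(triisopropylsilyloxy)-2H-chromen-2-yl]methanol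
Conditions: (H2IMes)(PCy3)Cl2Ru=CHPh (second-generation Grubbs catalyst, 3 mol%), CH2Cl2, 40 °C
Reagents that add atoms: none
Why: Ring-closing olefin metathesis between the styrene and the allylic vinyl group closes the six-membered 2H-pyran ring with loss of ethene; no bond to the quaternary center is broken.

Step 7
Reactants: 9 [(2S)-2,7-dimethyl-5-(triisopropylsilyloxy)-2H-chromen-2-yl]methanol
Product: 10 (2S)-2,7-dimethyl-5-(triisopropylsilyloxy)-2H-chromene-2-carbaldehyde
Conditions: Dess–Martin periodinane, pyridine, CH2Cl2, 0 °C to rt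
Reagents that add atoms: none
Why: Dess–Martin oxidation of the primary alcohol; the α-carbon is fully substituted and cannot epimerise, and pyridine buffers the acetic acid to protect the chromene.

Step 8
Reactants: 10 (2S)-2,7-dimethyl-5-(triisopropylsilyloxy)-2H-chromene-2-carbaldehyde
Product: 11 (2R)-2-ethenyl-2,7-dimethyl-5-(triisopropylsilyloxy)-2H-chromene
Conditions: Ph3PCH3Br, KOtBu, THF, 0 °C
Reagents that add atoms: methyltriphenylphosphonium bromide, C[P+](c1ccccc1)(c1ccccc1)c1ccccc1.[Br-]
Why: Wittig methylenation of the hindered α-aryloxy aldehyde; the second vinyl group is introduced only after the first has become part of the pyran ring, so the two alkenyl groups stay different and the center stays stereogenic (the descriptor changes to R by priority only).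

Step 9
Reactants: 11 (2R)-2-ethenyl-2,7-dimethyl-5-(triisopropylsilyloxy)-2H-chromene; 3 4,4-dimethylcyclohept-2-en-1-one
Product: 13 (3R)-3-{2-[(2R)-2,7-dimethyl-5-(triisopropylsilyloxy)-2H-chromen-2-yl]ethyl}-4,4-dimethyl-1-(trimethylsilyloxy)cyclohept-1-ene, via alkylzirconocene chloride 12 (not isolated)
Conditions: Cp2Zr(H)Cl (1.2 equiv), CH2Cl2, rt; then 3 (1.5 equiv), (CuOTf)2·C6H6 (5 mol%), binaphthol/bis(1-phenylethyl)amine phosphoramidite (10 mol%, enantiomer chosen for 3R), Me3SiCl, Et2O, rt; Et3N, pentane, filtration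
Reagents that add atoms: chlorotrimethylsilane, C[Si](C)(C)Cl
Why: Hydrozirconation of the terminal vinyl group (expected to be faster than addition to the ring-conjugated cis alkene, with zirconium on the primary carbon) followed by copper-catalysed asymmetric conjugate addition with silyl trapping of the enolate; the copper–phosphoramidite catalyst selects the enone face and sets the ring stereocenter as 3R under reagent control, and the silyl enol ether locks the enolate toward C2.

Step 10
Reactants: 13 (3R)-3-{2-[(2R)-2,7-dimethyl-5-(triisopropylsilyloxy)-2H-chromen-2-yl]ethyl}-4,4-dimethyl-1-(trimethylsilyloxy)cyclohept-1-ene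
Product: 16 (3S)-2-diazo-3-{2-[(2R)-2,7-dimethyl-5-(triisopropylsilyloxy)-2H-chromen-2-yl]ethyl}-4,4-dimethylcycloheptan-1-one, via lithium enolate 14 (not isolated), via trifluoroacetyl ketone 15 (not isolated)
Conditions: MeLi, THF, 0 °C; CF3CO2CH2CF3, −78 °C; aq. HCl work-up; then MeSO2N3, Et3N, H2O, MeCN, rt
Reagents that add atoms: methanesulfonyl azide, CS(=O)(=O)N=[N+]=[N-]
Why: MeLi cleavage of the silyl enol ether gives the lithium enolate without regiochemical scrambling, C-trifluoroacetylation activates C2, and deacylative (Regitz-type) diazo transfer places the diazo group on C2 next to the untouched stereocenter (its descriptor changes to S by priority only).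

Step 11
Reactants: 16 (3S)-2-diazo-3-{2-[(2R)-2,7-dimethyl-5-(triisopropylsilyloxy)-2H-chromen-2-yl]ethyl}-4,4-dimethylcycloheptan-1-one
Product: 18 methyl (2R)-2-{2-[(2R)-2,7-dimethyl-5-(triisopropylsilyloxy)-2H-chromen-2-yl]ethyl}-3,3-dimethylcyclohexane-1-carboxylate as a mixture of C1 epimers, via ketene 17 (not isolated)
Conditions: hν (violet LED, ca. 400 nm), MeOH–THF, 0 °C
Reagents that add atoms: methanol, CO
Why: Excitation of the diazoketone expels N2 and, in concert or through the singlet acylcarbene, the ring CH2 on the far side of the carbonyl migrates from the carbonyl carbon to the diazo carbon (Wolff rearrangement), giving the six-membered ketene 17 that methanol captures as the ester. The closest known reaction type is the photochemical Wolff ring contraction of cyclic 2-diazoketones to the next-lower cycloalkanecarboxylates. The cyclohexane is closed by a 1,2-alkyl shift (ring contraction by one carbon, not a cyclisation), and the former carbonyl carbon leaves the ring as the ester carbon. The side-chain stereocenter is not part of the migrating bond and is retained; the new ester-bearing stereocenter arises on protonation of the ester enol and is not relied on here, because it is equilibrated in step 12. The required regiochemistry (ester on the ring carbon next to the side-chain stereocenter) is secured by the position of the diazo group, fixed by the conjugate-addition enolate, and the rigid s-cis geometry of the cyclic diazoketone should favour ring contraction over a 1,2-hydride shift. Light near 400 nm is absorbed by the diazoketone but not by the 2H-chromene, which guards the quaternary ether center against photochemical pyran opening.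

Step 12
Reactants: 18 methyl (2R)-2-{2-[(2R)-2,7-dimethyl-5-(triisopropylsilyloxy)-2H-chromen-2-yl]ethyl}-3,3-dimethylcyclohexane-1-carboxylate (C1 epimers)
Product: 20 (1S,2R)-2-{2-[(2R)-5-hydroxy-2,7-dimethyl-2H-chromen-2-yl]ethyl}-3,3-dimethylcyclohexane-1-carboxylic acid (target), via trans ester phenol 19 (not isolated)
Conditions: NaOMe, MeOH, 65 °C; then LiOH, H2O, 65 °C; aq. HCl to pH 3
Reagents that add atoms: lithium hydroxide, [Li+].[OH-]
Why: Methoxide enolises the ester and should equilibrate the ester-bearing carbon to the trans (1S,2R) arrangement with side chain and ester both equatorial (an axial ester would clash with the axial methyl group), and it cleaves the aryl silyl ether; saponification and acidification then give the acid, while the side-chain stereocenter has no acidic hydrogen and is unaffected.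

**Compound list**

1 | 4,4-dimethylcyclohex-2-en-1-one | CC1(C)CCC(=O)C=C1 | starting material
2 | ethyl 5,5-dimethyl-2-oxocyclohept-3-ene-1-carboxylate (racemic) | CCOC(=O)C1CCC(C)(C)C=CC1=O | intermediate
3 | 4,4-dimethylcyclohept-2-en-1-one | CC1(C)CCCC(=O)C=C1 | intermediate
4 | 2,6-dihydroxy-4-methylbenzaldehyde (atranol) | Cc1cc(O)c(C=O)c(O)c1 | starting material
5 | 2-hydroxy-4-methyl-6-(triisopropylsilyloxy)benzaldehyde | Cc1cc(O)c(C=O)c(O[Si](C(C)C)(C(C)C)C(C)C)c1 | intermediate
6 | 2-ethenyl-5-methyl-3-(triisopropylsilyloxy)phenol | Cc1cc(O)c(C=C)c(O[Si](C(C)C)(C(C)C)C(C)C)c1 | intermediate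
7 | 2-ethenyl-2-methyloxirane (racemic) | CC1(C=C)CO1 | starting material
8 | (2S)-2-[2-ethenyl-5-methyl-3-(triisopropylsilyloxy)phenoxy]-2-methylbut-3-en-1-ol | Cc1cc(O[Si](C(C)C)(C(C)C)C(C)C)c(C=C)c(c1)O[C@](C)(CO)C=C | intermediate
9 | [(2S)-2,7-dimethyl-5-(triisopropylsilyloxy)-2H-chromen-2-yl]methanol | Cc1cc(O[Si](C(C)C)(C(C)C)C(C)C)c2c(c1)O[C@](C)(CO)C=C2 | intermediate
10 | (2S)-2,7-dimethyl-5-(triisopropylsilyloxy)-2H-chromene-2-carbaldehyde | Cc1cc(O[Si](C(C)C)(C(C)C)C(C)C)c2c(c1)O[C@](C)(C=O)C=C2 | intermediate
11 | (2R)-2-ethenyl-2,7-dimethyl-5-(triisopropylsilyloxy)-2H-chromene | Cc1cc(O[Si](C(C)C)(C(C)C)C(C)C)c2c(c1)O[C@](C)(C=C)C=C2 | intermediate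
12 | chlorobis(cyclopentadienyl){2-[(2R)-2,7-dimethyl-5-(triisopropylsilyloxy)-2H-chromen-2-yl]ethyl}zirconium | Cc1cc(O[Si](C(C)C)(C(C)C)C(C)C)c2c(c1)O[C@](C)(CC[Zr](Cl)(C1C=CC=C1)C1C=CC=C1)C=C2 | intermediate
13 | (3R)-3-{2-[(2R)-2,7-dimethyl-5-(triisopropylsilyloxy)-2H-chromen-2-yl]ethyl}-4,4-dimethyl-1-(trimethylsilyloxy)cyclohept-1-ene | Cc1cc(O[Si](C(C)C)(C(C)C)C(C)C)c2c(c1)O[C@](C)(CC[C@@H]1C=C(O[Si](C)(C)C)CCCC1(C)C)C=C2 | intermediate
14 | lithium (3R)-3-{2-[(2R)-2,7-dimethyl-5-(triisopropylsilyloxy)-2H-chromen-2-yl]ethyl}-4,4-dimethylcyclohept-1-en-1-olate | Cc1cc(O[Si](C(C)C)(C(C)C)C(C)C)c2c(c1)O[C@](C)(CC[C@@H]1C=C(O[Li])CCCC1(C)C)C=C2 | intermediate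
15 | (3R)-3-{2-[(2R)-2,7-dimethyl-5-(triisopropylsilyloxy)-2H-chromen-2-yl]ethyl}-4,4-dimethyl-2-(trifluoroacetyl)cycloheptan-1-one (C2 epimers, largely enolised) | Cc1cc(O[Si](C(C)C)(C(C)C)C(C)C)c2c(c1)O[C@](C)(CC[C@@H]1C(C(=O)C(F)(F)F)C(=O)CCCC1(C)C)C=C2 | intermediate
16 | (3S)-2-diazo-3-{2-[(2R)-2,7-dimethyl-5-(triisopropylsilyloxy)-2H-chromen-2-yl]ethyl}-4,4-dimethylcycloheptan-1-one | Cc1cc(O[Si](C(C)C)(C(C)C)C(C)C)c2c(c1)O[C@](C)(CC[C@@H]1C(=[N+]=[N-])C(=O)CCCC1(C)C)C=C2 | intermediate
17 | {(2S)-2-{2-[(2R)-2,7-dimethyl-5-(triisopropylsilyloxy)-2H-chromen-2-yl]ethyl}-3,3-dimethylcyclohexylidene}methanone (ketene) | Cc1cc(O[Si](C(C)C)(C(C)C)C(C)C)c2c(c1)O[C@](C)(CC[C@@H]1C(=C=O)CCCC1(C)C)C=C2 | intermediate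
18 | methyl (2R)-2-{2-[(2R)-2,7-dimethyl-5-(triisopropylsilyloxy)-2H-chromen-2-yl]ethyl}-3,3-dimethylcyclohexane-1-carboxylate (both C1 epimers; C1 left undefined in the SMILES) | Cc1cc(O[Si](C(C)C)(C(C)C)C(C)C)c2c(c1)O[C@](C)(CC[C@@H]1C(C(=O)OC)CCCC1(C)C)C=C2 | intermediate
19 | methyl (1S,2R)-2-{2-[(2R)-5-hydroxy-2,7-dimethyl-2H-chromen-2-yl]ethyl}-3,3-dimethylcyclohexane-1-carboxylate (present as its sodium phenoxide) | Cc1cc(O)c2c(c1)O[C@](C)(CC[C@@H]1[C@@H](C(=O)OC)CCCC1(C)C)C=C2 | intermediate
20 | (1S,2R)-2-{2-[(2R)-5-hydroxy-2,7-dimethyl-2H-chromen-2-yl]ethyl}-3,3-dimethylcyclohexane-1-carboxylic acid | Cc1cc(O)c2c(c1)O[C@](C)(CC[C@@H]1[C@@H](C(=O)O)CCCC1(C)C)C=C2 | target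

**Step count**

Total step count: 12. Longest linear sequence: 10 steps (from 4 through steps 3 to 12); the two-step preparation of 3 joins at step 9.

**Steps most likely to fail**

Step 9. The hydrozirconation may be incomplete or unselective (addition to the ring alkene, or internal addition followed by loss of aryloxide), the alkylzirconium may transfer only slowly to the γ,γ-disubstituted enone, and the facial selectivity may be poor. Fallback, from 11 back to 13: hydroboration of 11 with 9-borabicyclo[3.3.1]nonane would give the B-alkyl borane F1, which NaBO3·4H2O would oxidise to the primary alcohol F2. CBr4/PPh3 (Appel reaction) would convert F2 into the bromide F3, and Mg in THF below 25 °C would give the Grignard reagent F4. Asymmetric conjugate addition of F4 to 3, catalysed by CuBr·SMe2 and a ferrocenyl diphosphine of the Josiphos type in tBuOMe at −75 °C and quenched with Me3SiCl/Et3N, would return to 13. This replaces the in-situ alkene-derived nucleophile by a preformed, more reactive organomagnesium reagent and a different catalyst family.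

Step 11. The chromene may undergo photochemical electrocyclic opening of the pyran ring (which would erase the quaternary ether center), the carbene may undergo a 1,2-hydride shift to an enone, or it may insert into the O–H bond of methanol. Fallback, from 13 back to 18 without diazoketone or light: nonafluorobutanesulfonyl azide in MeCN at rt should add to the silyl enol ether in a dipolar cycloaddition, and the triazoline should lose N2 with the same 1,2-shift. Aqueous work-up would give the ring-contracted N-sulfonyl carboxamide F5. MeI/K2CO3 in DMF would give the N-methyl derivative F6, an activated acyl sulfonamide, and NaOMe in MeOH at 0 °C would cleave it to 18.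

Step 5. Enantioselectivity may erode if phenoxide attack outruns interconversion of the diastereomeric π-allyl complexes, attack may occur at the unsubstituted allyl terminus, and the tertiary allyl aryl ether may re-ionise. Fallback, from 6 back to 8: the achiral trisubstituted allylic carbonate F7 (from (2E)-4-(tert-butyldimethylsilyloxy)-3-methylbut-2-en-1-ol and methyl chloroformate) would be used in place of the vinyl epoxide. Asymmetric allylic etherification of 6 with F7, using zerovalent palladium and the same ligand class, would give the silyl-protected tertiary ether F8; the stereocenter would then be set by enantioface selection on an achiral π-allyl precursor, not by a dynamic kinetic process. Camphorsulfonic acid in MeOH at 0 °C would remove the primary silyl group and give 8.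

**Further compounds**

F1 | step 9 | 9-{2-[(2R)-2,7-dimethyl-5-(triisopropylsilyloxy)-2H-chromen-2-yl]ethyl}-9-borabicyclo[3.3.1]nonane | Cc1cc(O[Si](C(C)C)(C(C)C)C(C)C)c2c(c1)O[C@](C)(CCB1C3CCCC1CCC3)C=C2
F2 | step 9 | 2-[(2R)-2,7-dimethyl-5-(triisopropylsilyloxy)-2H-chromen-2-yl]ethan-1-ol | Cc1cc(O[Si](C(C)C)(C(C)C)C(C)C)c2c(c1)O[C@](C)(CCO)C=C2
F3 | step 9 | (2R)-2-(2-bromoethyl)-2,7-dimethyl-5-(triisopropylsilyloxy)-2H-chromene | Cc1cc(O[Si](C(C)C)(C(C)C)C(C)C)c2c(c1)O[C@](C)(CCBr)C=C2
F4 | step 9 | {2-[(2R)-2,7-dimethyl-5-(triisopropylsilyloxy)-2H-chromen-2-yl]ethyl}magnesium bromide | Cc1cc(O[Si](C(C)C)(C(C)C)C(C)C)c2c(c1)O[C@](C)(CC[Mg]Br)C=C2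
F5 | step 11 | (2R)-2-{2-[(2R)-2,7-dimethyl-5-(triisopropylsilyloxy)-2H-chromen-2-yl]ethyl}-3,3-dimethyl-N-(nonafluorobutylsulfonyl)cyclohexane-1-carboxamide (C1 epimers) | Cc1cc(O[Si](C(C)C)(C(C)C)C(C)C)c2c(c1)O[C@](C)(CC[C@@H]1C(C(=O)NS(=O)(=O)C(F)(F)C(F)(F)C(F)(F)C(F)(F)F)CCCC1(C)C)C=C2
F6 | step 11 | (2R)-2-{2-[(2R)-2,7-dimethyl-5-(triisopropylsilyloxy)-2H-chromen-2-yl]ethyl}-N,3,3-trimethyl-N-(nonafluorobutylsulfonyl)cyclohexane-1-carboxamide (C1 epimers) | Cc1cc(O[Si](C(C)C)(C(C)C)C(C)C)c2c(c1)O[C@](C)(CC[C@@H]1C(C(=O)N(C)S(=O)(=O)C(F)(F)C(F)(F)C(F)(F)C(F)(F)F)CCCC1(C)C)C=C2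
F7 | step 5 | (2E)-4-(tert-butyldimethylsilyloxy)-3-methylbut-2-en-1-yl methyl carbonate | COC(=O)OC/C=C(C)/CO[Si](C)(C)C(C)(C)C
F8 | step 5 | tert-butyl{[(2S)-2-[2-ethenyl-5-methyl-3-(triisopropylsilyloxy)phenoxy]-2-methylbut-3-en-1-yl]oxy}dimethylsilane | Cc1cc(O[Si](C(C)C)(C(C)C)C(C)C)c(C=C)c(c1)O[C@](C)(CO[Si](C)(C)C(C)(C)C)C=C
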